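**Retrosynthetic overview**
- The target comes from its bis-TBS ether, which opens by one retro-[2+2] to an achiral (E)-3,5-dimethoxy-2,6-diprenyl-3',4'-bis(silyloxy)stilbene. This is the protected form of the stilbene from which the plant is presumed to build the skeleton.
- Both rings form in that one operation. The cyclopentane closes first (C2a–C7a bond) and the cyclobutane second (C1–C2 bond). A stilbene radical cation paired with a chiral anion selects one of the two enantiotopic prenyl groups and sets all three stereocentres.
- The stilbene comes from a Horner–Wadsworth–Emmons union of a 2,6-diprenylbenzylphosphonate with 3,4-bis(TBSO)benzaldehyde.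
- The phosphonate comes from a double linear-selective Suzuki prenylation of the 2,6-dibromide, made with NBS from commercial diethyl 3,5-dimethoxybenzylphosphonate. The aldehyde comes from protocatechualdehyde and TBSCl.

Assumption: the sense of induction of the chiral anion cannot be predicted, so the first run shows which of the two equally accessible IDPi enantiomers furnishes the target, and that is the one used.

**Step 1**
Reactants: 1 diethyl (3,5-dimethoxybenzyl)phosphonate; 2 N-bromosuccinimide
Product: 3 diethyl (2,6-dibromo-3,5-dimethoxybenzyl)phosphonate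
Conditions: NBS (2.1 equiv), MeCN, 0 °C to rt, dark
Reagents that add atoms: N-bromosuccinimide, O=C1CCC(=O)N1Br
Why: Electrophilic aromatic bromination, in which C2 and C6 are each para to one OMe and ortho to the other while C4 is wedged between both OMe groups, so two equivalents of NBS under ionic conditions stop at the 2,6-dibromide without touching the P–CH2; no stereocentre is formed.

**Step 2**
Reactants: 3 diethyl (2,6-dibromo-3,5-dimethoxybenzyl)phosphonate; 4 prenylboronic acid pinacol ester
Product: 5 diethyl [3,5-dimethoxy-2,6-bis(3-methylbut-2-en-1-yl)benzyl]phosphonate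
Conditions: 4 (3.0 equiv), Pd-PEPPSI-IPent (5 mol %), 5 M aq KOH, THF, 70 °C
Reagents that add atoms: prenylboronic acid pinacol ester, CC(C)=CCB1OC(C)(C)C(C)(C)O1
Why: Double Suzuki–Miyaura allyl–aryl coupling, in which the very bulky NHC ligand and the di-ortho-substituted aryl group both favour reductive elimination from the sigma-allyl-Pd bound at its CH2 terminus, so both C–Br bonds give linear prenyl rather than reverse prenyl, and the phosphonate diester stays in the THF phase and survives; no stereocentre is formed.

**Step 3**
Reactants: 6 3,4-dihydroxybenzaldehyde; 7 tert-butyldimethylsilyl chloride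
Product: 8 3,4-bis(tert-butyldimethylsilyloxy)benzaldehyde
Conditions: TBSCl (2.4 equiv), imidazole (5 equiv), DMF, 0 °C to rt
Reagents that add atoms: tert-butyldimethylsilyl chloride, CC(C)(C)[Si](C)(C)Cl
Why: Imidazole-promoted O-silylation of both acidic catechol hydroxyls gives a fluoride-labile but still electron-donating mask that tolerates amide base and single-electron oxidation; no stereocentre is formed.

**Step 4**
Reactants: 5 diethyl [3,5-dimethoxy-2,6-bis(3-methylbut-2-en-1-yl)benzyl]phosphonate; 8 3,4-bis(tert-butyldimethylsilyloxy)benzaldehyde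
Product: 9 (E)-1-{2-[3,4-bis(tert-butyldimethylsilyloxy)phenyl]ethenyl}-3,5-dimethoxy-2,6-bis(3-methylbut-2-en-1-yl)benzene
Conditions: 5, KHMDS (1.1 equiv), THF, −78 °C; then 8, −78 °C to rt
Reagents that add atoms: none
Why: Horner–Wadsworth–Emmons olefination, in which the P–CH2 is the only site acidic enough for KHMDS at −78 °C, addition to the unhindered aldehyde is reversible, the clash between the 2,6-diprenylaryl group and ring B directs elimination to the E-alkene, and pre-forming the anion with a non-nucleophilic base spares the aryl silyl ethers; no stereocentre is formed, only the E geometry.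

**Step 5**
Reactants: 9 (E)-1-{2-[3,4-bis(tert-butyldimethylsilyloxy)phenyl]ethenyl}-3,5-dimethoxy-2,6-bis(3-methylbut-2-en-1-yl)benzene
Product: 11 4-[(2S,2aR,7aS)-4,6-dimethoxy-1,1-dimethyl-3-(3-methylbut-2-en-1-yl)-2,2a,7,7a-tetrahydro-1H-cyclobuta[a]inden-2-yl]benzene-1,2-diol, via bis-TBS cycloadduct 10 (not isolated)
Conditions: 2,3,6,7-tetramethoxy-9-(o-tolyl)thioxanthylium IDPi salt (3 mol %, its enantiomer chosen for (2S,2aR,7aS)-10), CH2Cl2/pentane 1:1 (0.02 M), green LED (525 nm), −90 °C, Ar, stopped at full conversion; then TBAF/AcOH (2.5 equiv each), THF, 0 °C, Ar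
Reagents that add atoms: none
Why: Proposed new method: the green-light-excited thioxanthylium cation oxidises the 3,4-disilyloxystyryl unit of 9 (about +1.2 V, far below the prenyl alkenes) to a radical cation whose only counterion in the apolar medium at −90 °C is the confined chiral imidodiphosphorimidate; because the 2,6-disubstituted ring A stands perpendicular to the alkene, its two enantiotopic prenyl groups lie over opposite alkene faces, the anion blocks one face, and the prenyl on the open face attacks the ring-A-bearing alkene carbon by 5-exo closure (C2a–C7a bond, cis fusion enforced by the bicyclo[3.2.0] frame) to give a tertiary-alkyl/para-oxybenzyl distonic radical cation, which closes the cyclobutane (C1–C2 bond) with the aryl group on the convex face trans to ring A as the E geometry dictates, and electron return from the reduced catalyst or from another molecule of 9 releases 10, so all three stereocentres arise in one desymmetrising event; the closest known reaction types are visible-light radical-cation intramolecular [2+2] cycloadditions of tethered electron-rich styrenes to bicyclo[3.2.0]heptanes and asymmetric counteranion-directed photoredox reactions of anethole-type radical cations; buffered fluoride then cleaves both aryl silyl ethers without affecting the methyl ethers, the prenyl alkene or the stereocentres.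

**Compound list**
1 | diethyl (3,5-dimethoxybenzyl)phosphonate | CCOP(=O)(Cc1cc(OC)cc(OC)c1)OCC | starting material
2 | N-bromosuccinimide | O=C1CCC(=O)N1Br | starting material
3 | diethyl (2,6-dibromo-3,5-dimethoxybenzyl)phosphonate | CCOP(=O)(Cc1c(Br)c(OC)cc(OC)c1Br)OCC | intermediate
4 | prenylboronic acid pinacol ester (4,4,5,5-tetramethyl-2-(3-methylbut-2-en-1-yl)-1,3,2-dioxaborolane) | CC(C)=CCB1OC(C)(C)C(C)(C)O1 | starting material
5 | diethyl [3,5-dimethoxy-2,6-bis(3-methylbut-2-en-1-yl)benzyl]phosphonate | CCOP(=O)(Cc1c(CC=C(C)C)c(OC)cc(OC)c1CC=C(C)C)OCC | intermediate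
6 | 3,4-dihydroxybenzaldehyde | O=Cc1ccc(O)c(O)c1 | starting material
7 | tert-butyldimethylsilyl chloride | CC(C)(C)[Si](C)(C)Cl | starting material
8 | 3,4-bis(tert-butyldimethylsilyloxy)benzaldehyde | O=Cc1ccc(O[Si](C)(C)C(C)(C)C)c(O[Si](C)(C)C(C)(C)C)c1 | intermediate
9 | (E)-1-{2-[3,4-bis(tert-butyldimethylsilyloxy)phenyl]ethenyl}-3,5-dimethoxy-2,6-bis(3-methylbut-2-en-1-yl)benzene | COc1cc(OC)c(CC=C(C)C)c(/C=C/c2ccc(O[Si](C)(C)C(C)(C)C)c(O[Si](C)(C)C(C)(C)C)c2)c1CC=C(C)C | intermediate
10 | (2S,2aR,7aS)-2-[3,4-bis(tert-butyldimethylsilyloxy)phenyl]-4,6-dimethoxy-1,1-dimethyl-3-(3-methylbut-2-en-1-yl)-2,2a,7,7a-tetrahydro-1H-cyclobuta[a]indene (ring-fusion H atoms cis, aryl on the convex face) | COc1cc(OC)c2c(c1CC=C(C)C)[C@@H]1[C@H](C2)C(C)(C)[C@H]1c1ccc(O[Si](C)(C)C(C)(C)C)c(O[Si](C)(C)C(C)(C)C)c1 | intermediate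
11 | 4-[(2S,2aR,7aS)-4,6-dimethoxy-1,1-dimethyl-3-(3-methylbut-2-en-1-yl)-2,2a,7,7a-tetrahydro-1H-cyclobuta[a]inden-2-yl]benzene-1,2-diol | COc1cc(OC)c2c(c1CC=C(C)C)[C@@H]1[C@H](C2)C(C)(C)[C@H]1c1ccc(O)c(O)c1 | target

**Step count:** 5 steps in total. The longest linear sequence is 4 steps (1 → 3 → 5 → 9 → 11).

**Steps most likely to fail**

Step 5 carries the most risk. The large substrate may sit poorly in the confined anion and give low ee. The strongly oxidising excited catalyst may also re-oxidise 10 and open the doubly benzylic cyclobutane bond. The fallback gives up asymmetric catalysis and the radical-cation manifold together. It sets out from 9 and runs the cycloaddition through the triplet state with the achiral sensitiser [Ir(dF(CF3)ppy)2(dtbbpy)]PF6 (blue LED, MeCN, rt). This gives 10 as a 1:1 mixture with its mirror image, the (2R,2aS,7aR)-bis-TBS cycloadduct F1. The two lipophilic silyl ethers are separated by preparative SFC on an amylose-carbamate chiral phase, and the route is rejoined at 10, which is desilylated as in step 5.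

Step 2 is second. Two consecutive linear-selective couplings at di-ortho-substituted, electron-rich C–Br bonds may give reverse-prenyl isomers or protodebromination. The fallback removes the regiochemical question. It sets out from 3 and couples with allylboronic acid pinacol ester, whose two allyl termini are identical (Pd(dppf)Cl2, aq KOH, THF, 65 °C), to give diethyl (2,6-diallyl-3,5-dimethoxybenzyl)phosphonate F2. A double cross-metathesis with excess 2-methyl-2-butene (Hoveyda–Grubbs II, CH2Cl2, 40 °C) then converts each allyl into prenyl and comes back to the route at 5.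

Step 4 is third. The anion of 5 is flanked by two prenyl groups, is twisted out of conjugation, and may add sluggishly or strip the silyl groups. The fallback forms the aryl–alkene bond instead of the C=C bond.
- It sets out from 5, which is olefinated with the smallest aldehyde (KHMDS, then monomeric formaldehyde from cracked paraformaldehyde, THF) to give 3,5-dimethoxy-2,6-bis(3-methylbut-2-en-1-yl)styrene F3.
- Commercial 4-bromocatechol is silylated with 7 and imidazole to give 4-bromo-1,2-bis(tert-butyldimethylsilyloxy)benzene F4.
- A Mizoroki–Heck coupling of F3 with F4 (Pd(OAc)2, P(o-tol)3, Et3N, DMF, 100 °C) arylates the unhindered terminal carbon and gives the E-stilbene, which comes back to the route at 9.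

**Further compounds**
F1 | step 5 | (2R,2aS,7aR)-2-[3,4-bis(tert-butyldimethylsilyloxy)phenyl]-4,6-dimethoxy-1,1-dimethyl-3-(3-methylbut-2-en-1-yl)-2,2a,7,7a-tetrahydro-1H-cyclobuta[a]indene (enantiomer of 10) | COc1cc(OC)c2c(c1CC=C(C)C)[C@H]1[C@@H](C2)C(C)(C)[C@@H]1c1ccc(O[Si](C)(C)C(C)(C)C)c(O[Si](C)(C)C(C)(C)C)c1
F2 | step 2 | diethyl (2,6-diallyl-3,5-dimethoxybenzyl)phosphonate | CCOP(=O)(Cc1c(CC=C)c(OC)cc(OC)c1CC=C)OCC
F3 | step 4 | 3,5-dimethoxy-2,6-bis(3-methylbut-2-en-1-yl)styrene | C=Cc1c(CC=C(C)C)c(OC)cc(OC)c1CC=C(C)C
F4 | step 4 | 4-bromo-1,2-bis(tert-butyldimethylsilyloxy)benzene | CC(C)(C)[Si](C)(C)Oc1ccc(Br)cc1O[Si](C)(C)C(C)(C)C
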